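At early times the two runs differ in one setting, the reagent: by 4.00 h ash showed 0 % of its substrate, while elm still held 63.6 % at 2.50 h and stood at 35.9 % after 30.0 h, close to the 35.0 % its reagent charge leaves at one reagent per substrate.

| flask | substrate | reagent | capture agent | remark | time |
|---|---|---|---|---|---|
| elm | 0.20 M | 0.13 M | 0.20 M | run made earlier |  |
| ash | 0.20 M | 0.93 M | 0.20 M | run made earlier |  |
| noon | 0.20 M | 0.800 M | 0.200 M |  | 30 h |
| dusk | 0.20 M | 0.100 M | 0.200 M |  | 30 h |

- elm (time / h: bis adduct / %, substrate / %): 2.50: 0.6, 63.6; 6.00: 0.9, 48.0; 12.0: 0.7, 39.8; 30.0: 0.9, 35.9
- ash (time / h: bis adduct / %, substrate / %): 4.00: 15.3, 0; 10.0: 24.1, 0; 20.0: 28.7, 0; 30.0: 28.4, 0.1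

(each reading ± 0.3 percentage points)

- which of these holds the largest part of the substrate at the end of noon (single product / bis adduct / substrate)
- which of these holds the largest part of the substrate at the end of dusk (single product / bis adduct / substrate)
- how much bis adduct is there at the end of noon, in percent of the substrate charged

- the numbers in the tables scatter by 0.3 percentage points (one standard deviation)

I took the settings in turn, writing amounts as fractions of the substrate charge. Time seemed to buy little late on in ash, which read 28.7 % of bis adduct at 20.0 h and 28.4 % at 30.0 h. Those two readings average to a bis adduct fraction d of 28.5 %, and reagent should raise bis adduct with whatever stays free after the first addition and the second, b, which in ash was 3.36.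

The capture agent I took as the rival for the single product, so that d = κ b ln(1/ρ), with ρ the fraction of capture agent left. Ash charged capture agent and substrate equally, so with the single product neglected, ρ equalled d. That gave 0.0677 for κ, the selectivity factor of second addition over capture at equal amounts, where an even contest would read one.

For noon, b is 2.71, and with ρ again equal to d the equation closes near 25.2 %. I expected the capture agent to take the remaining 74.8 %, so I committed to bis adduct for noon. In dusk the reagent, the limiting reagent, covers 50.0 % of the substrate, which left me substrate at about 50.0 %.

The forecast said single product for noon, substrate for dusk and 25 % of bis adduct, and it parts from me on noon's holder: “Single product therefore dominates at about 75%.”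

Noon ended with bis adduct ahead at 25.1 %, against 2.69 % of single product, and dusk with substrate ahead at 50.5 %.

    reagent + single product ⇌ bis adduct + by-product (K = 3.40, k = 0.0940 /M/h)
    substrate + reagent → single product + by-product (k = 2.10 /M/h)
    single product + capture agent → trapped intermediate (k = 1.20 /M/h)

Noon held 72.2 % as trapped intermediate, with 28 % of its capture agent and 69 % of its reagent left. Putting those two amounts into κ gave me 23.9 % of bis adduct against the 25.1 % found. The neighbour, noon with 0.080 M of capture agent, kept 7.9 % of that capture agent and 63 % of its reagent, so the same reckoning gave 43.5 %, and that flask held 47.5 % of bis adduct, with 15.7 % still as single product.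

The runs were generated by integration from invented constants; noise was put on by code.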